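Start from a ratio: Tuesday's target reading over Wednesday's at equal time. The two runs differ in the charge of reagent in the second phase by a factor of 2.00, and Wednesday's run is the flask asked about, followed further.

| flask | substrate | reagent in the second phase | remark | time | volume of the second phase over the first |
|---|---|---|---|---|---|
| Wednesday's | 0.050 M | 0.050 M | the very flask that is asked about, followed so far |  |  |
| Tuesday's | 0.050 M | 0.10 M | run made earlier |  |  |
| flask | 0.050 M | 0.0500 M |  | 40 h | 1.0 |

| Wednesday's: time / h | Wednesday's: target / % | Tuesday's: time / h | Tuesday's: target / % |
|---|---|---|---|
| 3.00 | 3.1 | 3.00 | 6.5 |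
| 6.00 | 7.1 | 6.00 | 14.0 |
| 10.0 | 10.9 | 10.0 | 18.7 |
| 20.0 | 9.1 | 15.0 | 18.0 |

(each reading ± 0.5 percentage points)

- charges count per volume of the first phase; a concentration in a rate is the amount of a species over the volume of its own phase; every rate counts per litre of the first phase
- the earlier runs hold the two phases in the same ratio of volumes as the flask asked about
- a reading or a percentage of target counts all its forms, free or not

- the best time, 40 h at the latest, for target
- the amount of target, in percent of the substrate charged, at that time

Climb the time scales. At 3.00 h the ratio reads 2.10, close to the charge ratio, so on this rung target grows in step with the charge. At 6.00 h it reads 1.97. At 10.0 h it reads 1.72, lower than the charge ratio, so target no longer keeps step. Keep this value as the run ratio, the factor that carries Tuesday's late readings over to Wednesday's flask.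

On the next rung Wednesday's run has a gap, so fill it. Divide Tuesday's 18.0% at 15.0 h by the run ratio to get 10.5% for Wednesday's flask at that time. Read this as the low side, since the ratio has been falling. By this estimate Wednesday's run stands nearly level between 10.0 h and 15.0 h, within a scatter of 0.5 percentage points, and its next reading is 9.1% at 20.0 h. Commit to a top near the middle, 12.5 h, at about 10.9%.

The forecast says 13 h and 11.8%, higher than this reckoning, on the ground that “Integrating on from 10.9% at 10 h adds roughly 1 point”.

The simulated flask peaks at 12.9 h with 10.9%.

    reagent in the reaction phase ⇌ reagent in the second phase, rate k1*([reagent in the reaction phase] - [reagent in the second phase]/K1) per volume of the first phase (partition coefficient = 1.40, kL = 3.10 × 10⁻⁵ /s)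
    substrate + reagent in the reaction phase → target (k = 9.80 × 10⁻⁴ /M/s)
    target ⇌ product in the second phase, rate k3*([target] - [product in the second phase]/K3) per volume of the first phase (partition coefficient = 1.40, kL = 6.20 × 10⁻⁴ /s)
    target → decomposed product (k = 1.10 × 10⁻⁴ /s)
    2 substrate → self-condensation product (k = 2.40 × 10⁻⁶ /M/s)
    reagent in the reaction phase → decomposed reagent (k = 1.80 × 10⁻⁵ /s)

Divide Tuesday's simulated top of 19.1%, its highest value up to its last reading, by the run ratio as read: it gives 11.2%, beside this flask's 10.9%. At 15.0 h the same division gave 10.5%, and the flask read then holds 10.8%. In this flask reaction-phase target has a half-life of 1.8 h towards decomposed product at 9.32 h, far shorter than the 40 h allowed. At 40.0 h this flask holds 48.1% decomposed product, more than its 3.88% target.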